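## Retrosynthetic overview

1. 23 ⇐ 22 (ester hydrolysis) ⇐ 21 ⇐ 20: both exocyclic methylenes (decalin C-3 and C-6, target numbering) are unveiled last from a bis(enol triflate) by Negishi coupling and protodesilylation.
2. 1,2-Dioxane (third ring formed): the C-3–C(α) bond comes from an asymmetric Mukaiyama-type addition of ketene acetal 18 to a peroxycarbenium ion; the O–C-6 bond comes from an asymmetric Markovnikov cyclisation of a hydroperoxy acetal made from 15 and H2O2.
3. Ring B (second ring): intramolecular Michael addition of a methyl ketone (from a vinyl group, Wacker) to the ring A enone, cis-fused.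
4. Ring A (first ring): amine-catalysed Michael addition of aldehyde 9 to but-3-en-2-one, then aldol condensation; decalin C-2 is set first, by amine-catalysed Michael addition of lactol 3 to vinyl ketone 6.
5. Building blocks: anhydride 1, Grignard reagent 4, Weinreb amide 5, enone 10, ketene acetal 18.

Assumption: 4 and 18 are bought as catalogue reagents, and the hands of the two IDPi catalysts in steps 11 and 12 are chosen to deliver the drawn configurations (both enantiomers would be screened).

## Route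

Step 1
Reactants: 1 anhydride 4,4-dimethyloxane-2,6-dione (3,3-dimethylglutaric anhydride)
Product: 2 lactone 4,4-dimethyloxan-2-one
Conditions: NaBH4, THF, 0 °C to rt; then 6 M HCl
Reagents that add atoms: none
Why: Hydride reduction of one carbonyl of the symmetrical cyclic anhydride gives a hydroxy acid that lactonises on acidification (anhydride-to-lactone reduction), and no stereocentre is formed.

Step 2
Reactants: 2 lactone 4,4-dimethyloxan-2-one
Product: 3 lactol 4,4-dimethyloxan-2-ol
Conditions: i-Bu2AlH, CH2Cl2, −78 °C; aq. potassium sodium tartrate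
Reagents that add atoms: none
Why: Partial reduction of a δ-lactone at low temperature stops at the lactol (lactone-to-lactol reduction), a masked 5-hydroxy-3,3-dimethylpentanal whose two arms are now different.

Step 3
Reactants: 4 Grignard reagent [2-(1,3-dioxolan-2-yl)ethyl]magnesium bromide; 5 Weinreb amide N-methoxy-N-methylprop-2-enamide
Product: 6 vinyl ketone 5-(1,3-dioxolan-2-yl)pent-1-en-3-one
Conditions: THF, −78 to 0 °C; poured into cold 1 M HCl/Et2O
Reagents that add atoms: none
Why: The chelated tetrahedral adduct of the Grignard reagent and the Weinreb amide survives until the quench, so addition stops at the ketone (Weinreb ketone synthesis), and the acidic quench keeps the released amine from adding to the enone.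

Step 4
Reactants: 3 lactol 4,4-dimethyloxan-2-ol; 6 vinyl ketone 5-(1,3-dioxolan-2-yl)pent-1-en-3-one
Product: 7 keto lactol (3S)-3-[5-(1,3-dioxolan-2-yl)-3-oxopentyl]-4,4-dimethyloxan-2-ol
Conditions: (S)-2-[diphenyl(trimethylsilyloxy)methyl]pyrrolidine (10 mol %), ethyl 3,4-dihydroxybenzoate (20 mol %), CHCl3, 4 °C
Reagents that add atoms: none
Why: The open hydroxy aldehyde form of 3 gives an E-enamine that adds to the vinyl ketone on the face away from the diphenyl(silyloxy)methyl group (enamine-catalysed asymmetric Michael addition of an aldehyde to an enone), which sets decalin C-2 as the first stereocentre before the adduct recloses to the lactol.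

Step 5
Reactants: 7 keto lactol (3S)-3-[5-(1,3-dioxolan-2-yl)-3-oxopentyl]-4,4-dimethyloxan-2-ol
Product: 8 diene alcohol (4R)-9-(1,3-dioxolan-2-yl)-4-ethenyl-3,3-dimethyl-7-methylidenenonan-1-ol
Conditions: Ph3PCH3Br (4 equiv), KOt-Bu (3.9 equiv), THF, 0 °C to rt
Reagents that add atoms: methyltriphenylphosphonium bromide, C[P+](c1ccccc1)(c1ccccc1)c1ccccc1.[Br-]
Why: Excess methylidene ylide methylenates both the ketone and the aldehyde in equilibrium with the lactol (Wittig olefination with lactol opening), giving the 1,1-disubstituted alkene needed for the peroxide and the vinyl group that masks the ring B methyl ketone, while the α-stereocentre, shielded by the neighbouring quaternary carbon, is not epimerised at this temperature.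

Step 6
Reactants: 8 diene alcohol (4R)-9-(1,3-dioxolan-2-yl)-4-ethenyl-3,3-dimethyl-7-methylidenenonan-1-ol
Product: 9 diene aldehyde (4R)-9-(1,3-dioxolan-2-yl)-4-ethenyl-3,3-dimethyl-7-methylidenenonanal
Conditions: TEMPO (10 mol %), PhI(OAc)2 (1.2 equiv), CH2Cl2, rt
Reagents that add atoms: none
Why: Oxoammonium-mediated oxidation of the primary alcohol stops at the aldehyde and leaves the alkenes and the acetal untouched (TEMPO oxidation).

Step 7
Reactants: 9 diene aldehyde (4R)-9-(1,3-dioxolan-2-yl)-4-ethenyl-3,3-dimethyl-7-methylidenenonanal; 10 enone but-3-en-2-one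
Product: 12 cyclohexenone (4S)-4-[(3R)-8-(1,3-dioxolan-2-yl)-3-ethenyl-2-methyl-6-methylideneoctan-2-yl]cyclohex-2-en-1-one, via keto aldehyde 11 (not isolated)
Conditions: (R)-2-[diphenyl(trimethylsilyloxy)methyl]pyrrolidine (10 mol %), ethyl 3,4-dihydroxybenzoate (20 mol %), 4 °C; then LiOH (0.5 equiv), i-PrOH, rt
Reagents that add atoms: none
Why: The enantiomeric amine catalyst controls the second enamine Michael addition (the existing centre is insulated by the quaternary carbon) and sets decalin C-8a, and base then closes ring A by intramolecular aldol condensation of the methyl ketone onto the aldehyde (Michael addition–aldol condensation route to 4-substituted cyclohex-2-enones).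

Step 8
Reactants: 12 cyclohexenone (4S)-4-[(3R)-8-(1,3-dioxolan-2-yl)-3-ethenyl-2-methyl-6-methylideneoctan-2-yl]cyclohex-2-en-1-one
Product: 13 enone methyl ketone (4S)-4-[(3S)-3-acetyl-8-(1,3-dioxolan-2-yl)-2-methyl-6-methylideneoctan-2-yl]cyclohex-2-en-1-one
Conditions: PdCl2 (10 mol %), CuCl (1 equiv), O2 (1 atm), DMF/H2O 7:1, rt
Reagents that add atoms: water, O
Why: Tsuji–Wacker oxidation turns the monosubstituted vinyl group into a methyl ketone with Markovnikov selectivity, while the 1,1-disubstituted alkene and the enone, both poor substrates for hydroxypalladation, stay intact.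

Step 9
Reactants: 13 enone methyl ketone (4S)-4-[(3S)-3-acetyl-8-(1,3-dioxolan-2-yl)-2-methyl-6-methylideneoctan-2-yl]cyclohex-2-en-1-one
Product: 14 cis-decalindione (3S,4aS,8aS)-3-[5-(1,3-dioxolan-2-yl)-3-methylidenepentyl]-4,4-dimethyloctahydronaphthalene-2,7(1H,3H)-dione
Conditions: pyrrolidine (30 mol %), AcOH (30 mol %), CH2Cl2, rt
Reagents that add atoms: none
Why: The less substituted enamine of the methyl ketone adds to the β-carbon of the enone through the three-atom tether on the neighbouring carbon (intramolecular enamine Michael addition, 6-exo), so the new bond can only form on the face that carries the tether and decalin C-4a is set with the cis ring fusion.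

Step 10
Reactants: 14 cis-decalindione (3S,4aS,8aS)-3-[5-(1,3-dioxolan-2-yl)-3-methylidenepentyl]-4,4-dimethyloctahydronaphthalene-2,7(1H,3H)-dione
Product: 15 bis(enol triflate) (3S,4aS,8aR)-3-[5-(1,3-dioxolan-2-yl)-3-methylidenepentyl]-4,4-dimethyl-3,4,4a,5,8,8a-hexahydronaphthalene-2,7-diyl bis(trifluoromethanesulfonate)
Conditions: KN(SiMe3)2 (2.5 equiv), PhNTf2 (2.5 equiv), THF, −78 °C
Reagents that add atoms: N-phenylbis(trifluoromethanesulfonimide), O=S(=O)(N(c1ccccc1)S(=O)(=O)C(F)(F)F)C(F)(F)F
Why: Kinetic deprotonation takes the ring B ketone at its unhindered CH2 and not at the C-2 methine, and O-triflation of both enolates (enol triflate formation) gives two acid-inert masked methylenes and removes the carbonyl next to C-2 so that it can no longer epimerise; the ring A triflate is drawn as the isomer with the double bond away from the ring fusion, and the other ring A isomer converges in step 14.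

Step 11
Reactants: 15 bis(enol triflate) (3S,4aS,8aR)-3-[5-(1,3-dioxolan-2-yl)-3-methylidenepentyl]-4,4-dimethyl-3,4,4a,5,8,8a-hexahydronaphthalene-2,7-diyl bis(trifluoromethanesulfonate)
Product: 17 peroxyacetal (3S,4aS,8aR)-3-{2-[(3S)-6-(2-hydroxyethoxy)-3-methyl-1,2-dioxan-3-yl]ethyl}-4,4-dimethyl-3,4,4a,5,8,8a-hexahydronaphthalene-2,7-diyl bis(trifluoromethanesulfonate), via hydroperoxy acetal 16 (not isolated)
Conditions: H2O2 (1.5 equiv, dry, in Et2O), IDPi acid (5 mol %; the enantiomer that gives the S tertiary peroxide centre), CHCl3, −20 °C to rt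
Reagents that add atoms: hydrogen peroxide, OO
Why: Proposed new method: the confined, strongly acidic imidodiphosphorimidate first opens the dioxolane so that H2O2 adds to give hydroperoxy acetal 16 and then, inside its chiral pocket, protonates the 1,1-disubstituted alkene while the tethered OOH group closes on the developing tertiary cation in a concerted, asynchronous 6-exo Markovnikov addition (the competing Prins closure would be 5-endo and the enol triflates are inert to acid), so the chiral anion chooses the face of the methyl/alkyl-substituted carbon and sets dioxane C-6; the closest known reactions are the IDPi-catalysed asymmetric intramolecular hydroalkoxylation of unactivated 1,1-disubstituted alkenes to 2,2-disubstituted cyclic ethers and the non-asymmetric acid-mediated cyclisation of unsaturated hydroperoxides to 1,2-dioxanes.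

Step 12
Reactants: 17 peroxyacetal (3S,4aS,8aR)-3-{2-[(3S)-6-(2-hydroxyethoxy)-3-methyl-1,2-dioxan-3-yl]ethyl}-4,4-dimethyl-3,4,4a,5,8,8a-hexahydronaphthalene-2,7-diyl bis(trifluoromethanesulfonate); 18 ketene acetal (E)-1-methoxy-1-(trimethylsilyloxy)prop-1-ene
Product: 20 dioxane ester methyl (2R)-2-[(3R,6S)-6-{2-[(2S,4aR,8aS)-1,1-dimethyl-3,6-bis(trifluoromethanesulfonyloxy)-1,2,4a,5,8,8a-hexahydronaphthalen-2-yl]ethyl}-6-methyl-1,2-dioxan-3-yl]propanoate, via silyl ether 19 (not isolated)
Conditions: 18 (3 equiv), IDPi acid (5 mol %; the enantiomer that gives the R centre at dioxane C-3), toluene, −60 °C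
Reagents that add atoms: none
Why: Proposed new method: the first equivalent of 18 silylates the catalyst and the free hydroxyl group, the silylium imidodiphosphorimidate ion pair then ionises the exocyclic alkoxy group to a cyclic peroxycarbenium ion held against the chiral anion, and the (E)-ketene acetal adds through an open antiperiplanar transition state to the exposed face, which sets dioxane C-3 by catalyst control (the C-6 methyl and chain are too alike to bias this 1,4-related centre) and is expected to place the α-methyl anti to the ring oxygen; the closest known reactions are the IDPi/silylium-catalysed asymmetric Mukaiyama-type additions of silyl ketene acetals to cyclic oxocarbenium ions from lactol derivatives and the achiral Lewis-acid additions of silyl ketene acetals to 3-alkoxy-1,2-dioxanes.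

Step 13
Reactants: 20 dioxane ester methyl (2R)-2-[(3R,6S)-6-{2-[(2S,4aR,8aS)-1,1-dimethyl-3,6-bis(trifluoromethanesulfonyloxy)-1,2,4a,5,8,8a-hexahydronaphthalen-2-yl]ethyl}-6-methyl-1,2-dioxan-3-yl]propanoate
Product: 21 bis(allylsilane) methyl (2R)-2-[(3R,6S)-6-{2-[(2S,4aS,8aS)-1,1-dimethyl-3,6-bis[(trimethylsilyl)methyl]-1,2,4a,5,8,8a-hexahydronaphthalen-2-yl]ethyl}-6-methyl-1,2-dioxan-3-yl]propanoate
Conditions: Me3SiCH2MgCl (5 equiv), ZnCl2 (5 equiv), THF, 0 °C; then 20, PdCl2(dppf) (10 mol %), THF, 40 °C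
Reagents that add atoms: (trimethylsilyl)methylmagnesium chloride, C[Si](C)(C)C[Mg]Cl
Why: Twofold Negishi coupling of the enol triflates with the mild (trimethylsilyl)methylzinc reagent gives the two allylsilanes, the chelating diphosphine leaves no free phosphine to reduce the dialkyl peroxide, and the organozinc reagent attacks neither the ester nor the O–O bond.

Step 14
Reactants: 21 bis(allylsilane) methyl (2R)-2-[(3R,6S)-6-{2-[(2S,4aS,8aS)-1,1-dimethyl-3,6-bis[(trimethylsilyl)methyl]-1,2,4a,5,8,8a-hexahydronaphthalen-2-yl]ethyl}-6-methyl-1,2-dioxan-3-yl]propanoate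
Product: 22 methyl ester methyl (2R)-2-[(3R,6S)-6-{2-[(2R,4aS,8aS)-1,1-dimethyl-3,6-dimethylidenedecahydronaphthalen-2-yl]ethyl}-6-methyl-1,2-dioxan-3-yl]propanoate
Conditions: p-TsOH·H2O (20 mol %), wet CH2Cl2, 0 °C
Reagents that add atoms: none
Why: Each allylsilane is protonated at the ring carbon γ to silicon and the β-silyl cation loses silicon to give the exocyclic methylene (SE2' protodesilylation) far faster than the product alkenes are protonated, and because every protonated carbon becomes a CH2 group no stereocentre is formed.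

Step 15
Reactants: 22 methyl ester methyl (2R)-2-[(3R,6S)-6-{2-[(2R,4aS,8aS)-1,1-dimethyl-3,6-dimethylidenedecahydronaphthalen-2-yl]ethyl}-6-methyl-1,2-dioxan-3-yl]propanoate
Product: 23 target acid (2R)-2-[(3R,6S)-6-{2-[(2R,4aS,8aS)-1,1-dimethyl-3,6-dimethylidenedecahydronaphthalen-2-yl]ethyl}-6-methyl-1,2-dioxan-3-yl]propanoic acid
Conditions: LiOH (3 equiv), THF/H2O 3:1, 0 °C to rt; then 1 M HCl to pH 3, 0 °C
Reagents that add atoms: lithium hydroxide, [Li+].[OH-]
Why: Mild saponification of the methyl ester (ester hydrolysis) is the usual last step for β-peroxy esters of this class and at 0 °C should neither epimerise the α-carbon nor open the dioxane by retro-Michael reaction.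

## Compound list

1 | anhydride 4,4-dimethyloxane-2,6-dione (3,3-dimethylglutaric anhydride) | CC1(C)CC(=O)OC(=O)C1 | starting material
2 | lactone 4,4-dimethyloxan-2-one | CC1(C)CCOC(=O)C1 | intermediate
3 | lactol 4,4-dimethyloxan-2-ol | CC1(C)CCOC(O)C1 | intermediate
4 | Grignard reagent [2-(1,3-dioxolan-2-yl)ethyl]magnesium bromide | Br[Mg]CCC1OCCO1 | starting material
5 | Weinreb amide N-methoxy-N-methylprop-2-enamide | C=CC(=O)N(C)OC | starting material
6 | vinyl ketone 5-(1,3-dioxolan-2-yl)pent-1-en-3-one | C=CC(=O)CCC1OCCO1 | intermediate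
7 | keto lactol (3S)-3-[5-(1,3-dioxolan-2-yl)-3-oxopentyl]-4,4-dimethyloxan-2-ol (both anomers) | OC1OCCC(C)(C)[C@@H]1CCC(=O)CCC1OCCO1 | intermediate
8 | diene alcohol (4R)-9-(1,3-dioxolan-2-yl)-4-ethenyl-3,3-dimethyl-7-methylidenenonan-1-ol | OCCC(C)(C)[C@H](CCC(=C)CCC1OCCO1)C=C | intermediate
9 | diene aldehyde (4R)-9-(1,3-dioxolan-2-yl)-4-ethenyl-3,3-dimethyl-7-methylidenenonanal | O=CCC(C)(C)[C@H](CCC(=C)CCC1OCCO1)C=C | intermediate
10 | enone but-3-en-2-one | CC(=O)C=C | starting material
11 | keto aldehyde (2R)-2-[(3R)-8-(1,3-dioxolan-2-yl)-3-ethenyl-2-methyl-6-methylideneoctan-2-yl]-5-oxohexanal | CC(=O)CC[C@@H](C=O)C(C)(C)[C@H](CCC(=C)CCC1OCCO1)C=C | intermediate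
12 | cyclohexenone (4S)-4-[(3R)-8-(1,3-dioxolan-2-yl)-3-ethenyl-2-methyl-6-methylideneoctan-2-yl]cyclohex-2-en-1-one | O=C1CC[C@@H](C=C1)C(C)(C)[C@H](CCC(=C)CCC1OCCO1)C=C | intermediate
13 | enone methyl ketone (4S)-4-[(3S)-3-acetyl-8-(1,3-dioxolan-2-yl)-2-methyl-6-methylideneoctan-2-yl]cyclohex-2-en-1-one | O=C1CC[C@@H](C=C1)C(C)(C)[C@H](CCC(=C)CCC1OCCO1)C(C)=O | intermediate
14 | cis-decalindione (3S,4aS,8aS)-3-[5-(1,3-dioxolan-2-yl)-3-methylidenepentyl]-4,4-dimethyloctahydronaphthalene-2,7(1H,3H)-dione | O=C1CC[C@H]2[C@@H](C1)CC(=O)[C@@H](CCC(=C)CCC1OCCO1)C2(C)C | intermediate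
15 | bis(enol triflate) (3S,4aS,8aR)-3-[5-(1,3-dioxolan-2-yl)-3-methylidenepentyl]-4,4-dimethyl-3,4,4a,5,8,8a-hexahydronaphthalene-2,7-diyl bis(trifluoromethanesulfonate) | O=S(=O)(OC1=CC[C@H]2[C@@H](C1)C=C(OS(=O)(=O)C(F)(F)F)[C@@H](CCC(=C)CCC1OCCO1)C2(C)C)C(F)(F)F | intermediate
16 | hydroperoxy acetal (3S,4aS,8aR)-3-[5-hydroperoxy-5-(2-hydroxyethoxy)-3-methylidenepentyl]-4,4-dimethyl-3,4,4a,5,8,8a-hexahydronaphthalene-2,7-diyl bis(trifluoromethanesulfonate) | O=S(=O)(OC1=CC[C@H]2[C@@H](C1)C=C(OS(=O)(=O)C(F)(F)F)[C@@H](CCC(=C)CCC(OO)OCCO)C2(C)C)C(F)(F)F | intermediate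
17 | peroxyacetal (3S,4aS,8aR)-3-{2-[(3S)-6-(2-hydroxyethoxy)-3-methyl-1,2-dioxan-3-yl]ethyl}-4,4-dimethyl-3,4,4a,5,8,8a-hexahydronaphthalene-2,7-diyl bis(trifluoromethanesulfonate) (both acetal epimers) | O=S(=O)(OC1=CC[C@H]2[C@@H](C1)C=C(OS(=O)(=O)C(F)(F)F)[C@@H](CC[C@@]1(C)CCC(OCCO)OO1)C2(C)C)C(F)(F)F | intermediate
18 | ketene acetal (E)-1-methoxy-1-(trimethylsilyloxy)prop-1-ene | C/C=C(/O[Si](C)(C)C)OC | starting material
19 | silyl ether (3S,4aS,8aR)-4,4-dimethyl-3-(2-{(3S)-3-methyl-6-[2-(trimethylsilyloxy)ethoxy]-1,2-dioxan-3-yl}ethyl)-3,4,4a,5,8,8a-hexahydronaphthalene-2,7-diyl bis(trifluoromethanesulfonate) | O=S(=O)(OC1=CC[C@H]2[C@@H](C1)C=C(OS(=O)(=O)C(F)(F)F)[C@@H](CC[C@@]1(C)CCC(OCCO[Si](C)(C)C)OO1)C2(C)C)C(F)(F)F | intermediate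
20 | dioxane ester methyl (2R)-2-[(3R,6S)-6-{2-[(2S,4aR,8aS)-1,1-dimethyl-3,6-bis(trifluoromethanesulfonyloxy)-1,2,4a,5,8,8a-hexahydronaphthalen-2-yl]ethyl}-6-methyl-1,2-dioxan-3-yl]propanoate | O=S(=O)(OC1=CC[C@H]2[C@@H](C1)C=C(OS(=O)(=O)C(F)(F)F)[C@@H](CC[C@@]1(C)CC[C@H]([C@@H](C)C(=O)OC)OO1)C2(C)C)C(F)(F)F | intermediate
21 | bis(allylsilane) methyl (2R)-2-[(3R,6S)-6-{2-[(2S,4aS,8aS)-1,1-dimethyl-3,6-bis[(trimethylsilyl)methyl]-1,2,4a,5,8,8a-hexahydronaphthalen-2-yl]ethyl}-6-methyl-1,2-dioxan-3-yl]propanoate | C[Si](C)(C)CC1=CC[C@H]2[C@@H](C1)C=C(C[Si](C)(C)C)[C@@H](CC[C@@]1(C)CC[C@H]([C@@H](C)C(=O)OC)OO1)C2(C)C | intermediate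
22 | methyl ester methyl (2R)-2-[(3R,6S)-6-{2-[(2R,4aS,8aS)-1,1-dimethyl-3,6-dimethylidenedecahydronaphthalen-2-yl]ethyl}-6-methyl-1,2-dioxan-3-yl]propanoate | C=C1CC[C@H]2[C@@H](C1)CC(=C)[C@@H](CC[C@@]1(C)CC[C@H]([C@@H](C)C(=O)OC)OO1)C2(C)C | intermediate
23 | target acid (2R)-2-[(3R,6S)-6-{2-[(2R,4aS,8aS)-1,1-dimethyl-3,6-dimethylidenedecahydronaphthalen-2-yl]ethyl}-6-methyl-1,2-dioxan-3-yl]propanoic acid (CNP0363961.1) | C=C1CC[C@H]2[C@@H](C1)CC(=C)[C@@H](CC[C@@]1(C)CC[C@H]([C@@H](C)C(=O)O)OO1)C2(C)C | target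

## Step count and risks

Total steps: 15. Longest linear sequence: 14 steps (1 to 23 through steps 1, 2 and 4–15; step 3 is a one-step branch).

The three steps most likely to fail:

Step 11 (new). The cyclisation has no direct precedent: the hydroperoxy acetal may decompose under strong acid (Criegee-type loss to an ester), free H2O2 may add to the alkene outside the catalyst pocket, and the catalyst may not distinguish methyl from the alkyl chain on a dioxane-forming substrate. The fallback sets out from 15 and uses known chemistry: cobalt-catalysed hydroperoxysilylation of the 1,1-disubstituted alkene (Co(acac)2, O2, Et3SiH, ClCH2CH2Cl) gives the tertiary triethylsilyl peroxide F1 as a 1:1 mixture at the new carbon. Acid (p-TsOH, CH2Cl2) then removes silicon and closes the peroxide onto the acetal carbon. This comes back to the route at 17, now as both epimers at the quaternary peroxide carbon, which are separated by HPLC after step 12.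

Step 12 (new). Peroxycarbenium ions have not been used with chiral counter-anions; facial control against a near-symmetrical C-6 and the anti/syn ratio at the α-methyl are both untested, and the silylium acid may cleave the tertiary C–O bond. The fallback sets out from 15, comes back at 20, and is the established sequence for this compound class. Acetal hydrolysis (AcOH/H2O/THF) gives the aldehyde F2. Wittig reaction with methyl 2-(triphenyl-λ5-phosphanylidene)propanoate gives the (E)-enoate F3. Cobalt-catalysed hydroperoxysilylation of the electron-rich alkene (Co(acac)2, O2, Et3SiH) gives the silyl peroxide F4. HCl in MeOH followed by Et2NH in CF3CH2OH frees the hydroperoxide and triggers intramolecular peroxa-Michael addition. 20 is then separated from its dioxane diastereomers by HPLC.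

Step 13. Zerovalent palladium or the organozinc reagent may cleave the O–O bond, and the ring B triflate sits next to a fully substituted carbon. The fallback sets out from 14 and comes back at 22: the ketones are left unmasked, the conditions of step 11 applied to 14 give the peroxyacetal dione F5, the conditions of step 12 then give the diketo ester F6, and a double Wittig methylenation (Ph3PCH3Br, KOt-Bu, THF, 0 °C) installs both methylenes at the end. Its weak points are the hindered ring B ketone and possible epimerisation at decalin C-2.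

Further compounds
F1 | step 11 | triethylsilyl peroxide (3S,4aS,8aR)-3-{5-(1,3-dioxolan-2-yl)-3-methyl-3-[(triethylsilyl)peroxy]pentyl}-4,4-dimethyl-3,4,4a,5,8,8a-hexahydronaphthalene-2,7-diyl bis(trifluoromethanesulfonate) (both epimers at the peroxide carbon) | O=S(=O)(OC1=CC[C@H]2[C@@H](C1)C=C(OS(=O)(=O)C(F)(F)F)[C@@H](CCC(C)(CCC1OCCO1)OO[Si](CC)(CC)CC)C2(C)C)C(F)(F)F
F2 | step 12 | aldehyde (3S,4aS,8aR)-4,4-dimethyl-3-(3-methylidene-6-oxohexyl)-3,4,4a,5,8,8a-hexahydronaphthalene-2,7-diyl bis(trifluoromethanesulfonate) | O=S(=O)(OC1=CC[C@H]2[C@@H](C1)C=C(OS(=O)(=O)C(F)(F)F)[C@@H](CCC(=C)CCC=O)C2(C)C)C(F)(F)F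
F3 | step 12 | (E)-enoate methyl (2E)-8-[(2S,4aR,8aS)-1,1-dimethyl-3,6-bis(trifluoromethanesulfonyloxy)-1,2,4a,5,8,8a-hexahydronaphthalen-2-yl]-2-methyl-6-methylideneoct-2-enoate | O=S(=O)(OC1=CC[C@H]2[C@@H](C1)C=C(OS(=O)(=O)C(F)(F)F)[C@@H](CCC(=C)CC/C=C(\C)C(=O)OC)C2(C)C)C(F)(F)F
F4 | step 12 | silyl peroxide methyl (2E)-8-[(2S,4aR,8aS)-1,1-dimethyl-3,6-bis(trifluoromethanesulfonyloxy)-1,2,4a,5,8,8a-hexahydronaphthalen-2-yl]-2,6-dimethyl-6-[(triethylsilyl)peroxy]oct-2-enoate (both epimers at the peroxide carbon) | O=S(=O)(OC1=CC[C@H]2[C@@H](C1)C=C(OS(=O)(=O)C(F)(F)F)[C@@H](CCC(C)(CC/C=C(\C)C(=O)OC)OO[Si](CC)(CC)CC)C2(C)C)C(F)(F)F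
F5 | step 13 | peroxyacetal dione (3S,4aS,8aS)-3-{2-[(3S)-6-(2-hydroxyethoxy)-3-methyl-1,2-dioxan-3-yl]ethyl}-4,4-dimethyloctahydronaphthalene-2,7(1H,3H)-dione | O=C1CC[C@H]2[C@@H](C1)CC(=O)[C@@H](CC[C@@]1(C)CCC(OCCO)OO1)C2(C)C
F6 | step 13 | diketo ester methyl (2R)-2-[(3R,6S)-6-{2-[(2S,4aS,8aS)-1,1-dimethyl-3,6-dioxodecahydronaphthalen-2-yl]ethyl}-6-methyl-1,2-dioxan-3-yl]propanoate | O=C1CC[C@H]2[C@@H](C1)CC(=O)[C@@H](CC[C@@]1(C)CC[C@H]([C@@H](C)C(=O)OC)OO1)C2(C)C
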